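## Retrosynthetic overview

1. The last events are fluoride removal of a silyl group from the ring B phenol and, before it, para-oxidative dearomatization of a 2-allyl-5-methoxy-4-alkylphenol in methanol. This makes ring A (the cyclohexadienone) and its quaternary C–OMe centre under 1,2-induction from the side-chain methine.
2. The allyl group is placed on ring A by ortho-bromination and Stille coupling after the key step, because a terminal alkene would not survive copper hydride.
3. Key disconnection: the bond between the side-chain CH2 and C-1 of ring B (the guaiacyl ring). The CH2 and the neighbouring methyl-bearing CH on ring A are the two carbons of an exocyclic C=CH2 (an isopropenyl group on ring A). Ligand-controlled CuH addition puts H on the methine carbon and the metal on CH2 (polarity reversal of the alkene), and palladium couples that carbon with the ring B aryl bromide.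
4. No ring is constructed: ring A comes from 4-bromo-3-methoxyphenol and ring B from 4-bromo-2-methoxyphenol. Ring A is dearomatized in the penultimate step.

Key step: step 4

Assumption: (R)-DTBM-SEGPHOS is taken as the ligand antipode that delivers the (2R) product; if the sense proves opposite, the commercial (S) antipode is used and nothing else changes.

Remark: the target SMILES corresponds to the (4R) ring carbon and the (2R) side-chain carbon.

## Route

Step 1
Reactants: 1 4-bromo-3-methoxyphenol
Product: 2 4-(benzyloxy)-1-bromo-2-methoxybenzene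
Conditions: BnBr, K2CO3, DMF, 23 °C
Reagents that add atoms: benzyl bromide, BrCc1ccccc1
Why: Williamson ether synthesis on the phenoxide; the benzyl ether masks the ring A oxygen through the copper hydride step and can later be removed by hydrogenolysis without touching an aryl silyl ether.

Step 2
Reactants: 2 4-(benzyloxy)-1-bromo-2-methoxybenzene; 3 4,4,5,5-tetramethyl-2-(prop-1-en-2-yl)-1,3,2-dioxaborolane
Product: 4 4-(benzyloxy)-2-methoxy-1-(prop-1-en-2-yl)benzene
Conditions: Pd(dppf)Cl2 (3 mol %), K2CO3, dioxane/H2O (4:1), 90 °C
Reagents that add atoms: none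
Why: Suzuki–Miyaura coupling of an electron-rich aryl bromide with an alkenylboronate installs the exocyclic C=CH2 unit that carries both side-chain carbons needed for the key step.

Step 3
Reactants: 5 4-bromo-2-methoxyphenol
Product: 6 (4-bromo-2-methoxyphenoxy)tri(propan-2-yl)silane
Conditions: i-Pr3SiCl, imidazole, DMF, 23 °C
Reagents that add atoms: chlorotri(propan-2-yl)silane, CC(C)[Si](Cl)(C(C)C)C(C)C
Why: Imidazole-promoted silylation of the phenol; the bulky aryl silyl ether should survive the silanolate base of step 4, hydrogenolysis, bromination, Stille coupling and the iodine oxidant, and is cleaved by fluoride at the end.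

Step 4
Reactants: 4 4-(benzyloxy)-2-methoxy-1-(prop-1-en-2-yl)benzene; 6 (4-bromo-2-methoxyphenoxy)tri(propan-2-yl)silane
Product: 8 {4-[(2R)-2-[4-(benzyloxy)-2-methoxyphenyl]propyl]-2-methoxyphenoxy}tri(propan-2-yl)silane, via alkylcopper intermediate 7 (not isolated)
Conditions: Cu(OAc)2 (5 mol %), (R)-DTBM-SEGPHOS (5.5 mol %), [Pd(cinnamyl)Cl]2 (2 mol %), BrettPhos (4.4 mol %), MePh2SiH, NaOSiMe3, THF, 45 °C
Reagents that add atoms: none
Why: Copper hydride carrying DTBM-SEGPHOS should add across the exocyclic C=CH2 of 4 with hydride to the internal carbon and copper to the terminal CH2 (alkylcopper 7); 7 should then transmetalate to the BrettPhos-ligated arylpalladium bromide formed from 6 and zerovalent palladium, and C(sp3)–C(sp2) reductive elimination forges the CH2–aryl bond. The closest known reaction type is the dual CuH/Pd-catalysed enantioselective anti-Markovnikov hydroarylation of 1,1-disubstituted alkenes with aryl bromides. No ring is closed. The one new stereocenter, the methyl-bearing methine, is set in the hydrocupration by the chiral bisphosphine, which distinguishes the large aryl from the small methyl substituent of the alkene; it lies beta to the metal and is untouched by transmetalation and reductive elimination. The step needs terminal regioselectivity, secured by the 1,1-disubstitution and by the ortho-methoxy group, which twists ring A out of conjugation and disfavours a tertiary benzylic copper species. It also needs coupling to outrun reduction of the aryl bromide, secured by fast oxidative addition to the BrettPhos–palladium catalyst and by the absence of any other alkene.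

Step 5
Reactants: 8 {4-[(2R)-2-[4-(benzyloxy)-2-methoxyphenyl]propyl]-2-methoxyphenoxy}tri(propan-2-yl)silane
Product: 9 3-methoxy-4-[(2R)-1-{3-methoxy-4-[tri(propan-2-yl)silyloxy]phenyl}propan-2-yl]phenol
Conditions: H2 (1 atm), Pd/C, EtOAc, 23 °C
Reagents that add atoms: none
Why: Hydrogenolysis of a benzyl aryl ether over palladium; no alkene is present yet, and the aryl silyl ether and the benzylic stereocenter are inert.

Step 6
Reactants: 9 3-methoxy-4-[(2R)-1-{3-methoxy-4-[tri(propan-2-yl)silyloxy]phenyl}propan-2-yl]phenol
Product: 10 2-bromo-5-methoxy-4-[(2R)-1-{3-methoxy-4-[tri(propan-2-yl)silyloxy]phenyl}propan-2-yl]phenol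
Conditions: NBS, i-Pr2NH (10 mol %), CH2Cl2, −40 to 0 °C
Reagents that add atoms: N-bromosuccinimide, O=C1CCC(=O)N1Br
Why: Amine-catalysed ortho-bromination of a phenol (electrophilic aromatic substitution): of the two positions ortho to OH only the one para to the methoxy group is unhindered and doubly activated, and the free phenol ring is far more reactive than the silylated ring B.

Step 7
Reactants: 10 2-bromo-5-methoxy-4-[(2R)-1-{3-methoxy-4-[tri(propan-2-yl)silyloxy]phenyl}propan-2-yl]phenol; 11 tributyl(prop-2-en-1-yl)stannane
Product: 12 5-methoxy-4-[(2R)-1-{3-methoxy-4-[tri(propan-2-yl)silyloxy]phenyl}propan-2-yl]-2-(prop-2-en-1-yl)phenol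
Conditions: Pd(PPh3)4 (5 mol %), toluene, 100 °C
Reagents that add atoms: none
Why: Stille coupling transfers the allyl group to the brominated carbon under neutral conditions that leave the free phenol and the silyl ether untouched.

Step 8
Reactants: 12 5-methoxy-4-[(2R)-1-{3-methoxy-4-[tri(propan-2-yl)silyloxy]phenyl}propan-2-yl]-2-(prop-2-en-1-yl)phenol
Product: 14 (4R)-4,5-dimethoxy-4-[(2R)-1-{3-methoxy-4-[tri(propan-2-yl)silyloxy]phenyl}propan-2-yl]-2-(prop-2-en-1-yl)cyclohexa-2,5-dien-1-one, via aryloxyiodane intermediate 13 (not isolated)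
Conditions: PhI(OAc)2, MeOH, −20 °C
Reagents that add atoms: methanol, CO
Why: Para-selective oxidative dearomatization of a 4-alkylphenol by trivalent iodine in methanol (ligand exchange to 13, then attack of methanol at the alkyl-bearing para carbon with loss of iodobenzene) should give the 4-alkyl-4-methoxycyclohexadienone, and the quaternary centre should be set by 1,2-induction: allylic 1,3-strain holds the methine C–H in the ring plane next to the flanking OMe, so that methanol enters from the face of the small methyl group, anti to the CH2-aryl arm, which corresponds to (4R).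

Step 9
Reactants: 14 (4R)-4,5-dimethoxy-4-[(2R)-1-{3-methoxy-4-[tri(propan-2-yl)silyloxy]phenyl}propan-2-yl]-2-(prop-2-en-1-yl)cyclohexa-2,5-dien-1-one
Product: 15 (4R)-4-[(2R)-1-(4-hydroxy-3-methoxyphenyl)propan-2-yl]-4,5-dimethoxy-2-(prop-2-en-1-yl)cyclohexa-2,5-dien-1-one
Conditions: Bu4NF, AcOH, THF, 0 °C
Reagents that add atoms: none
Why: Fluoride-mediated cleavage of the aryl silyl ether, buffered with acetic acid so that the phenoxide is protonated at once and the cross-conjugated dienone, its enol ether and both stereocenters are not exposed to base.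

## Compound list

1 | 4-bromo-3-methoxyphenol | COc1cc(O)ccc1Br | starting material
2 | 4-(benzyloxy)-1-bromo-2-methoxybenzene | COc1cc(OCc2ccccc2)ccc1Br | intermediate
3 | 4,4,5,5-tetramethyl-2-(prop-1-en-2-yl)-1,3,2-dioxaborolane (isopropenylboronic acid pinacol ester) | CC(=C)B1OC(C)(C)C(C)(C)O1 | starting material
4 | 4-(benzyloxy)-2-methoxy-1-(prop-1-en-2-yl)benzene | C=C(C)c1ccc(OCc2ccccc2)cc1OC | intermediate
5 | 4-bromo-2-methoxyphenol | COc1cc(Br)ccc1O | starting material
6 | (4-bromo-2-methoxyphenoxy)tri(propan-2-yl)silane | COc1cc(Br)ccc1O[Si](C(C)C)(C(C)C)C(C)C | intermediate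
7 | {(2S)-2-[4-(benzyloxy)-2-methoxyphenyl]propyl}copper, monovalent copper bound to (R)-DTBM-SEGPHOS (ligand not drawn; same spatial arrangement at the methine as in 8, the descriptor changes only through the sequence rule) | C[C@H](C[Cu])c1ccc(OCc2ccccc2)cc1OC | intermediate (not isolated)
8 | {4-[(2R)-2-[4-(benzyloxy)-2-methoxyphenyl]propyl]-2-methoxyphenoxy}tri(propan-2-yl)silane | C[C@H](Cc1ccc(O[Si](C(C)C)(C(C)C)C(C)C)c(OC)c1)c1ccc(OCc2ccccc2)cc1OC | intermediate
9 | 3-methoxy-4-[(2R)-1-{3-methoxy-4-[tri(propan-2-yl)silyloxy]phenyl}propan-2-yl]phenol | C[C@H](Cc1ccc(O[Si](C(C)C)(C(C)C)C(C)C)c(OC)c1)c1ccc(O)cc1OC | intermediate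
10 | 2-bromo-5-methoxy-4-[(2R)-1-{3-methoxy-4-[tri(propan-2-yl)silyloxy]phenyl}propan-2-yl]phenol | C[C@H](Cc1ccc(O[Si](C(C)C)(C(C)C)C(C)C)c(OC)c1)c1cc(Br)c(O)cc1OC | intermediate
11 | tributyl(prop-2-en-1-yl)stannane (allyltributylstannane) | C=CC[Sn](CCCC)(CCCC)CCCC | starting material
12 | 5-methoxy-4-[(2R)-1-{3-methoxy-4-[tri(propan-2-yl)silyloxy]phenyl}propan-2-yl]-2-(prop-2-en-1-yl)phenol | C=CCc1cc([C@H](C)Cc2ccc(O[Si](C(C)C)(C(C)C)C(C)C)c(OC)c2)c(OC)cc1O | intermediate
13 | acetoxy(phenyl)-λ3-iodanyl ether of phenol 12 (aryloxyiodane) | C=CCc1cc([C@H](C)Cc2ccc(O[Si](C(C)C)(C(C)C)C(C)C)c(OC)c2)c(OC)cc1OI(OC(C)=O)c1ccccc1 | intermediate (not isolated)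
14 | (4R)-4,5-dimethoxy-4-[(2R)-1-{3-methoxy-4-[tri(propan-2-yl)silyloxy]phenyl}propan-2-yl]-2-(prop-2-en-1-yl)cyclohexa-2,5-dien-1-one | C=CCC1=C[C@](OC)([C@H](C)Cc2ccc(O[Si](C(C)C)(C(C)C)C(C)C)c(OC)c2)C(OC)=CC1=O | intermediate
15 | (4R)-4-[(2R)-1-(4-hydroxy-3-methoxyphenyl)propan-2-yl]-4,5-dimethoxy-2-(prop-2-en-1-yl)cyclohexa-2,5-dien-1-one | C=CCC1=C[C@](OC)([C@H](C)Cc2ccc(O)c(OC)c2)C(OC)=CC1=O | target

## Step count and risks

Total step count: 9. Longest linear sequence: 8 steps (steps 1, 2, 4, 5, 6, 7, 8, 9); step 3 is the one-step side branch.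

The three steps most likely to fail are these.

**Step 8 (dearomatization).** Methanol may discriminate too weakly between the methyl and CH2-aryl faces of the cationic ring, giving poor facial selectivity at the quaternary carbon. Loss of the benzylic proton to a quinone methide, or capture of the oxidized ring by the tethered ring B, may also compete. The fallback sets out from 12 and replaces substrate control by reagent control. Hydroxylative dearomatization with a preformed C2-symmetric, lactamide-derived chiral aryl-λ3-iodane in MeCN/H2O at 0 °C should give the para-quinol (4R)-4-hydroxy-5-methoxy-4-[(2R)-1-{3-methoxy-4-[tri(propan-2-yl)silyloxy]phenyl}propan-2-yl]-2-(prop-2-en-1-yl)cyclohexa-2,5-dien-1-one F2. Its diastereomers, being hydrogen-bond donors, should be easier to separate. O-Methylation of the tertiary alcohol (MeI, Ag2O, CH2Cl2) then comes back to the route at 14.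

**Step 4 (key step).** Hydrocupration of the ortho-substituted 2-arylpropene may be slow or poorly enantioselective, so that reduction of the aryl bromide or silyl exchange at the ring B oxygen by the silanolate takes over. The fallback sets out from 4 and separates the two events. Cobalt-catalysed enantioselective hydroboration (CoCl2 complex of a chiral iminopyridine–oxazoline ligand, NaBHEt3, pinacolborane, THF, 23 °C) should give the alkylboronate 2-{(2R)-2-[4-(benzyloxy)-2-methoxyphenyl]propyl}-4,4,5,5-tetramethyl-1,3,2-dioxaborolane F1. A B-alkyl Suzuki–Miyaura coupling of F1 with 6 (Pd(OAc)2, RuPhos, K3PO4, toluene/H2O, 90 °C) forms the same CH2–aryl bond and comes back to the route at 8.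

**Step 7 (allylation).** Oxidative addition into the electron-rich bromophenol may be sluggish, with protodebromination and migration of the allyl double bond into conjugation at the temperature needed. The fallback sets out from 9 and bypasses 10. O-Allylation (allyl bromide, K2CO3, acetone, 56 °C) should give the allyl aryl ether {2-methoxy-4-[(2R)-2-{2-methoxy-4-[(prop-2-en-1-yl)oxy]phenyl}propyl]phenoxy}tri(propan-2-yl)silane F3. Thermal aromatic Claisen rearrangement (PhNEt2, 190 °C) should move the allyl group preferentially to the ortho carbon para to the methoxy group; after removal of the regioisomer this comes back to the route at 12.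

## Further compounds

F1 | step 4 | 2-{(2R)-2-[4-(benzyloxy)-2-methoxyphenyl]propyl}-4,4,5,5-tetramethyl-1,3,2-dioxaborolane | C[C@H](CB1OC(C)(C)C(C)(C)O1)c1ccc(OCc2ccccc2)cc1OC
F2 | step 8 | (4R)-4-hydroxy-5-methoxy-4-[(2R)-1-{3-methoxy-4-[tri(propan-2-yl)silyloxy]phenyl}propan-2-yl]-2-(prop-2-en-1-yl)cyclohexa-2,5-dien-1-one | C=CCC1=C[C@](O)([C@H](C)Cc2ccc(O[Si](C(C)C)(C(C)C)C(C)C)c(OC)c2)C(OC)=CC1=O
F3 | step 7 | {2-methoxy-4-[(2R)-2-{2-methoxy-4-[(prop-2-en-1-yl)oxy]phenyl}propyl]phenoxy}tri(propan-2-yl)silane | C=CCOc1ccc([C@H](C)Cc2ccc(O[Si](C(C)C)(C(C)C)C(C)C)c(OC)c2)c(OC)c1
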